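The route rests on making the central benzene (ring B) from two open-chain pieces. Around ring B every second carbon carries oxygen (C2, C4, C6). The others carry carbon: isobutyryl on C1 and the bridge methylenes on C3 and C5. This 1,3,5-polarity lets C3–C6 come from the dienol ether of a self-Claisen β-keto ester and C1–C2 from a β-ethoxy ynone. One [4+2] cycloaddition with loss of methanol forges C2–C3 and C1–C6, closes and aromatises ring B, and places all six substituents. The precursor already holds the outer arenes (rings A and C) on finished CH2 bridges, with their enolisable isobutyryl ketones masked as TMS enol ethers. Dealkylation and gem-dimethylation of rings A and C finish the synthesis.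

Key step: step 8

Assumption: rings A and C of the target are β-triketones that equilibrate between enol tautomers, so the tautomer of the given SMILES is used. The target has no stereocentre.

Conventions:
- Ring B is numbered C1 (isobutyryl) to C6.
- Each outer ring is numbered C1' (bridge), C2', C3' (free CH), C4', C5' (isobutyryl), C6'.
- Ar = 2,4,6-trimethoxy-3-(2-methylpropanoyl)phenyl.
- ArSi = 2,4,6-trimethoxy-3-[2-methyl-1-(trimethylsilyloxy)prop-1-enyl]phenyl.

Design points:
- The α-CH of the outer aryl isopropyl ketones is about as acidic as the γ-CH2 that has to be removed to make the diene. Selective enolisation cannot be relied on, so all three sites are silylated on purpose. The two extra enol ethers fall off in the work-up of the key step and cost no extra step.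
- The Claisen step is run under equilibrating conditions for the same reason.
- The ynone is made from an N-methoxy-N-methylamide, not from the acid chloride, to exclude double addition.
- The outer ring is acylated after the side chain is in place, on the more electron-rich arene. This allows a start from commercial 2,4,6-trimethoxybenzaldehyde.

Step 1
Reactants: 1 2,4,6-trimethoxybenzaldehyde; 2 trimethyl phosphonoacetate
Product: 4 methyl (E)-3-(2,4,6-trimethoxyphenyl)prop-2-enoate, via sodiated phosphonoacetate 3 (not isolated)
Conditions: 2, NaH, THF, 0 °C; then 1, 0 °C → reflux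
Reagents that add atoms: none
Why: Horner–Wadsworth–Emmons olefination of a non-enolisable aryl aldehyde with a stabilised phosphonate carbanion should give the E-cinnamate, and the alkene geometry is without consequence because the double bond is saturated in step 2.

Step 2
Reactants: 4 methyl (E)-3-(2,4,6-trimethoxyphenyl)prop-2-enoate
Product: 5 methyl 3-(2,4,6-trimethoxyphenyl)propanoate
Conditions: H2 (1 atm), 10% Pd/C, MeOH, rt
Reagents that add atoms: none
Why: Catalytic hydrogenation saturates the conjugated alkene while aryl methyl ethers and the ester are inert under these conditions.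

Step 3
Reactants: 5 methyl 3-(2,4,6-trimethoxyphenyl)propanoate; 6 isobutyryl chloride
Product: 7 methyl 3-[2,4,6-trimethoxy-3-(2-methylpropanoyl)phenyl]propanoate
Conditions: 6 (1.1 equiv), Bi(OTf)3 (5 mol %), 1,2-dichloroethane, 50 °C
Reagents that add atoms: none
Why: Friedel–Crafts acylation of a trialkoxy-activated arene whose two free positions are equivalent gives one regioisomer, the first acyl group deactivates the ring against a second acylation, and a catalytic metal triflate avoids the ortho-demethylation that stoichiometric AlCl3 tends to cause.

Step 4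
Reactants: 7 methyl 3-[2,4,6-trimethoxy-3-(2-methylpropanoyl)phenyl]propanoate (two molecules)
Product: 9 racemic methyl 5-Ar-2-(Ar-methyl)-3-oxopentanoate, via sodium enolate 8 (not isolated)
Conditions: NaH (0.6 equiv per ester), THF, reflux; then 1 M HCl, 0 °C
Reagents that add atoms: none
Why: The Claisen self-condensation is pulled under equilibrating conditions to the stabilised enolate 8, whereas acylation of an outer ketone enolate would give a non-enolisable 2,2-dimethyl-1,3-diketone that reverts by retro-Claisen cleavage, so the isobutyryl groups are tolerated.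

Step 5
Reactants: 9 racemic methyl 5-Ar-2-(Ar-methyl)-3-oxopentanoate
Product: 10 methyl 5-Ar-2-(Ar-methyl)-3-(trimethylsilyloxy)pent-2-enoate (E/Z mixture)
Conditions: TMSCl (1.8 equiv), Et3N (1.6 equiv), toluene, rt; filtration, concentration
Reagents that add atoms: chlorotrimethylsilane, C[Si](C)(C)Cl
Why: Soft enolisation with O-silylation touches only the 1,3-dicarbonyl unit, which alone is acidic enough for Et3N, and the geometry of the new double bond does not matter because it becomes the central single bond of the diene.

Step 6
Reactants: 10 methyl 5-Ar-2-(Ar-methyl)-3-(trimethylsilyloxy)pent-2-enoate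
Product: 11 (1Z,3Z)-1-methoxy-1,3-bis(trimethylsilyloxy)-5-ArSi-2-(ArSi-methyl)penta-1,3-diene
Conditions: TMSCl (4.5 equiv), then LDA (3.6 equiv) dropwise, THF, −78 → 0 °C; pentane, filtration under Ar, used crude
Reagents that add atoms: chlorotrimethylsilane, C[Si](C)(C)Cl
Why: Kinetic γ-deprotonation of a β-silyloxy enoate with in situ O-silylation is the standard entry to 1-alkoxy-1,3-bis(silyloxy)dienes, the excess of base and TMSCl converts the two competing outer ketones into TMS enol ethers so that one defined compound results, and allylic strain against the substituent on the neighbouring diene carbon should place the terminal CH2ArSi group outward (3Z).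

Step 7
Reactants: 12 ethoxyacetylene; 13 N-methoxy-N-methylisobutyramide
Product: 16 1-ethoxy-4-methylpent-1-yn-3-one, via lithium ethoxyacetylide 14 (not isolated), via tetrahedral lithium adduct 15 (not isolated)
Conditions: 12, n-BuLi, THF, −78 °C; 13, −78 → 0 °C; cold sat aq NH4Cl; short-path distillation
Reagents that add atoms: none
Why: In this Weinreb ketone synthesis the chelated adduct 15 survives until the quench and so blocks the second addition that an acid chloride would invite, and the cold near-neutral work-up avoids hydration of the push–pull alkyne.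

Step 8
Reactants: 11 (1Z,3Z)-1-methoxy-1,3-bis(trimethylsilyloxy)-5-ArSi-2-(ArSi-methyl)penta-1,3-diene; 16 1-ethoxy-4-methylpent-1-yn-3-one
Product: 19 1-[2-ethoxy-4,6-dihydroxy-3,5-bis(Ar-methyl)phenyl]-2-methylpropan-1-one, via cyclohexadiene cycloadduct 17 (not isolated), via tetrasilylated arene 18 (not isolated)
Conditions: 16 (2.5 equiv), toluene (2 M), 80 °C, sealed tube, Ar; then 1 M HCl, THF, rt
Reagents that add atoms: none
Why: Diene 11 is doubly donor-activated, so its terminal carbon (future C3) attacks the ethoxy-bearing β-carbon of ynone 16 (future C2), the only conjugate-acceptor site, and the emerging allenolate carbon (C1) then bonds to the ketene acetal carbon (C6), which amounts to a polarity-matched and strongly asynchronous Diels–Alder reaction giving 1,4-cyclohexadiene 17. The closest known reaction type is the cycloaddition–aromatisation of 1-alkoxy-1,3-bis(silyloxy)butadienes with acetylenic ketones and esters to resorcinols; the extra β-ethoxy donor and the fully substituted diene lower the rate, hence high concentration, excess 16 and 80 °C, a ceiling chosen because ethoxyalkynes shed ethylene by a retro-ene path at higher temperature. Ring B closes in an intermolecular [4π+2π] mode as a six-membered carbocycle, which in the stepwise limit is a 6-exo-trig capture of the O-silylated ester carbon C6 by C1. The mixed silyl methyl ketal at C6 of 17 expels methanol with loss of the C3 hydrogen to give arene 18, so the two transient sp3 centres (C3 and C6, cis by suprafacial addition) disappear and no stereocentre has to be controlled, and dilute acid then frees the C4 and C6 phenols and returns both outer enol ethers to isobutyryl ketones. The step needs regioselectivity, secured by the matched donor and acceptor termini, access to the s-cis conformer, secured by the outward (3Z) terminal substituent and the buttressing C4 and C5 substituents, and chemoselectivity over the tetrasubstituted outer enol ethers, which are much weaker and more hindered nucleophiles. Strong Lewis acids such as TiCl4 are left out because they steer dienes of this kind into a (3+3) annulation through C3 and C5 onto the ketone carbonyl.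

Step 9
Reactants: 19 1-[2-ethoxy-4,6-dihydroxy-3,5-bis(Ar-methyl)phenyl]-2-methylpropan-1-one
Product: 20 1-[2,4,6-trihydroxy-3,5-bis({2,4,6-trihydroxy-3-(2-methylpropanoyl)phenyl}methyl)phenyl]-2-methylpropan-1-one
Conditions: BBr3 (15 equiv), CH2Cl2, −78 °C → rt, Ar; then ice/H2O
Reagents that add atoms: none
Why: Lewis acid ether cleavage with BBr3 removes the six methyl groups and the ethyl group by bromide attack on the alkyl carbon of each boron-complexed ether, while the aryl ketones and the diarylmethane C–C bonds should stay intact at or below room temperature.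

Step 10
Reactants: 20 1-[2,4,6-trihydroxy-3,5-bis({2,4,6-trihydroxy-3-(2-methylpropanoyl)phenyl}methyl)phenyl]-2-methylpropan-1-one
Product: 21 onind (target)
Conditions: NaOMe (7 equiv), MeI (4.2 equiv), MeOH, 0 °C → rt, Ar; then 1 M HCl
Reagents that add atoms: iodomethane, CI
Why: Dearomatising double C-methylation of acylphloroglucinolates goes to C3' of rings A and C, the only unsubstituted and least hindered nucleophilic carbons, each ring then becomes a stabilised and far less nucleophilic β-triketone anion, and the limited MeI together with the full substitution of ring B should hold back further alkylation.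

Compound list
1 | 2,4,6-trimethoxybenzaldehyde | COc1cc(OC)c(C=O)c(OC)c1 | starting material
2 | trimethyl phosphonoacetate | COC(=O)CP(=O)(OC)OC | starting material
3 | sodium carbanion of trimethyl phosphonoacetate | [Na+].COC(=O)[CH-]P(=O)(OC)OC | intermediate
4 | methyl (E)-3-(2,4,6-trimethoxyphenyl)prop-2-enoate | COC(=O)/C=C/c1c(OC)cc(OC)cc1OC | intermediate
5 | methyl 3-(2,4,6-trimethoxyphenyl)propanoate | COC(=O)CCc1c(OC)cc(OC)cc1OC | intermediate
6 | isobutyryl chloride | CC(C)C(=O)Cl | starting material
7 | methyl 3-[2,4,6-trimethoxy-3-(2-methylpropanoyl)phenyl]propanoate | COC(=O)CCc1c(OC)cc(OC)c(C(=O)C(C)C)c1OC | intermediate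
8 | sodium enolate of β-keto ester 9 | [Na+].COC(=O)C(Cc1c(OC)cc(OC)c(C(=O)C(C)C)c1OC)=C([O-])CCc1c(OC)cc(OC)c(C(=O)C(C)C)c1OC | intermediate
9 | methyl 5-Ar-2-(Ar-methyl)-3-oxopentanoate (racemic, labile α-centre) | COC(=O)C(Cc1c(OC)cc(OC)c(C(=O)C(C)C)c1OC)C(=O)CCc1c(OC)cc(OC)c(C(=O)C(C)C)c1OC | intermediate
10 | methyl 5-Ar-2-(Ar-methyl)-3-(trimethylsilyloxy)pent-2-enoate (E/Z mixture, geometry lost in step 6) | COC(=O)C(Cc1c(OC)cc(OC)c(C(=O)C(C)C)c1OC)=C(O[Si](C)(C)C)CCc1c(OC)cc(OC)c(C(=O)C(C)C)c1OC | intermediate
11 | (1Z,3Z)-1-methoxy-1,3-bis(trimethylsilyloxy)-5-ArSi-2-(ArSi-methyl)penta-1,3-diene (key-step precursor) | CO/C(O[Si](C)(C)C)=C(Cc1c(OC)cc(OC)c(C(O[Si](C)(C)C)=C(C)C)c1OC)/C(O[Si](C)(C)C)=C/Cc1c(OC)cc(OC)c(C(O[Si](C)(C)C)=C(C)C)c1OC | intermediate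
12 | ethoxyacetylene | CCOC#C | starting material
13 | N-methoxy-N-methylisobutyramide | CON(C)C(=O)C(C)C | starting material
14 | lithium ethoxyacetylide | [Li+].[C-]#COCC | intermediate
15 | lithium 1-ethoxy-3-[methoxy(methyl)amino]-4-methylpent-1-yn-3-olate (racemic) | [Li+].CCOC#CC([O-])(C(C)C)N(C)OC | intermediate
16 | 1-ethoxy-4-methylpent-1-yn-3-one | CCOC#CC(=O)C(C)C | intermediate
17 | cyclohexa-1,4-diene cycloadduct: C1 isobutyryl, C2 OEt, C3 H and CH2ArSi, C4 OTMS, C5 CH2ArSi, C6 OMe and OTMS (racemic, C3-CH2ArSi cis to C6-OMe) | CCOC1=C(C(=O)C(C)C)[C@](OC)(O[Si](C)(C)C)C(Cc2c(OC)cc(OC)c(C(O[Si](C)(C)C)=C(C)C)c2OC)=C(O[Si](C)(C)C)[C@H]1Cc3c(OC)cc(OC)c(C(O[Si](C)(C)C)=C(C)C)c3OC | intermediate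
18 | 1-[2-ethoxy-4,6-bis(trimethylsilyloxy)-3,5-bis(ArSi-methyl)phenyl]-2-methylpropan-1-one | CCOc1c(C(=O)C(C)C)c(O[Si](C)(C)C)c(Cc2c(OC)cc(OC)c(C(O[Si](C)(C)C)=C(C)C)c2OC)c(O[Si](C)(C)C)c1Cc1c(OC)cc(OC)c(C(O[Si](C)(C)C)=C(C)C)c1OC | intermediate
19 | 1-[2-ethoxy-4,6-dihydroxy-3,5-bis(Ar-methyl)phenyl]-2-methylpropan-1-one (key-step product) | CCOc1c(C(=O)C(C)C)c(O)c(Cc2c(OC)cc(OC)c(C(=O)C(C)C)c2OC)c(O)c1Cc1c(OC)cc(OC)c(C(=O)C(C)C)c1OC | intermediate
20 | 1-[2,4,6-trihydroxy-3,5-bis({2,4,6-trihydroxy-3-(2-methylpropanoyl)phenyl}methyl)phenyl]-2-methylpropan-1-one | CC(C)C(=O)c1c(O)c(Cc2c(O)cc(O)c(C(=O)C(C)C)c2O)c(O)c(Cc2c(O)cc(O)c(C(=O)C(C)C)c2O)c1O | intermediate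
21 | onind | CC(C)C(=O)C1=C(O)C(Cc2c(O)c(CC3=C(O)C(C)(C)C(=O)C(C(=O)C(C)C)=C3O)c(O)c(C(=O)C(C)C)c2O)=C(O)C(C)(C)C1=O | target

Total step count: 10. Longest linear sequence: 9 steps (steps 1–6 and 8–10). Step 7 is a one-step side branch.

Steps most likely to fail

Step 8. The ethoxy donor may make the dienophile too sluggish. On long heating the ynone could then be consumed by retro-ene loss of ethylene, and the diene by silyl migration or adventitious hydrolysis. The process might also stop after the first bond through silyl transfer to the allenolate. The fallback makes the two bonds in separate polar operations. It sets out from 11 and 16 and comes back at 19. A vinylogous Mukaiyama–Michael addition (BF3·OEt2, CH2Cl2, −78 °C, quenched cold, mild acidic work-up) would form only C2–C3. It would give the open-chain methyl 5-ethoxy-8-methyl-3,7-dioxo-2,4-bis(Ar-methyl)non-5-enoate F1 as a mixture of epimers and alkene isomers. NaH in THF would then generate the extended dienolate by removal of the C3 hydrogen. Attack of C1 on the ester carbon C6 (Dieckmann-type Claisen cyclisation), loss of methoxide and tautomerisation would give 19. The alternative aldol closure through C5 gives a quaternary aldolate that cannot aromatise and is reversible, so equilibration should drain into the arene.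

Step 10. Alkylation may run on to the bridge-bearing carbons C1' or to oxygen. Ring B may also be attacked. Alkoxide may fragment and recombine the methylene bridges, which would scramble the rings. The fallback gives up late methylation and installs the gem-dimethyl groups on a monomer. It sets out from 6 (with commercial phloroglucinol) and comes back at 21. Friedel–Crafts acylation (AlCl3, CH2Cl2/MeNO2) would give phlorisobutyrophenone F2. Part of this would be gem-dimethylated (MeI, NaOMe, MeOH) to isobutyrylfilicinic acid F3. Condensation of F2 with two equivalents each of F3 and aqueous formaldehyde in dilute KOH, followed by acidification, would give 21. This is the classical methylene-bridging of phloroglucinols. Its price is a statistical product mixture that needs chromatographic separation.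

Step 6. Several things may go wrong here:
- Enolisation may be incomplete.
- C-silylation may compete.
- The ketene acetal may hydrolyse on handling.
- The inward (3E) isomer, which cannot reach the s-cis conformer, may form.

The fallback avoids strong base and leaves the ketones unmasked. It sets out from 9, bypasses 10 and 11, and comes back at 19. Soft enolisation with TMSOTf (2.3 equiv) and Et3N (2.6 equiv) in Et2O at 0 °C should silylate the β-keto ester twice. The di-ortho-substituted aryl isopropyl ketones react more slowly with the limited reagent. This should give (1Z,3Z)-1-methoxy-1,3-bis(trimethylsilyloxy)-5-Ar-2-(Ar-methyl)penta-1,3-diene F4. This diene would be taken with 16 through the cycloaddition and acidic work-up of step 8 to 19.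

Further compounds
F1 | step 8 | methyl 5-ethoxy-8-methyl-3,7-dioxo-2,4-bis(Ar-methyl)non-5-enoate (mixture of epimers and alkene isomers) | COC(=O)C(Cc1c(OC)cc(OC)c(C(=O)C(C)C)c1OC)C(=O)C(Cc1c(OC)cc(OC)c(C(=O)C(C)C)c1OC)C(OCC)=CC(=O)C(C)C
F2 | step 10 | phlorisobutyrophenone, 1-(2,4,6-trihydroxyphenyl)-2-methylpropan-1-one | CC(C)C(=O)c1c(O)cc(O)cc1O
F3 | step 10 | isobutyrylfilicinic acid, 3,5-dihydroxy-4,4-dimethyl-2-(2-methylpropanoyl)cyclohexa-2,5-dien-1-one | CC(C)C(=O)C1=C(O)C=C(O)C(C)(C)C1=O
F4 | step 6 | (1Z,3Z)-1-methoxy-1,3-bis(trimethylsilyloxy)-5-Ar-2-(Ar-methyl)penta-1,3-diene | CO/C(O[Si](C)(C)C)=C(Cc1c(OC)cc(OC)c(C(=O)C(C)C)c1OC)/C(O[Si](C)(C)C)=C/Cc1c(OC)cc(OC)c(C(=O)C(C)C)c1OC
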